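Overview: Numbering as in ent-kaurane. Ring A = C10, C1, C2, C3, C4, C5 (C20 methyl on C10; C18 methyl and C19 acid on C4; C6 acid on C5). Ring C = C8, C9, C11, C12, C13, C14 (C11 ketone; C7 aldehyde on C8). Ring D = C8, C14, C13, C16, C15 (C17 methylene on C16).
Enabling feature: ring A carries two cis-vicinal carboxyl carbons, C19 on quaternary C4 and C6 on C5, directly beside quaternary C10, and C6 stands 1,5 to the C11 ketone across the hindered C9–C10 bond. C19 can therefore first be a ring member, the ketone between C4 and C5 of a seven-membered ring C10–C1–C2–C3–C4–C19–C5.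
Key disconnection: in that ring the C19 ketone and the C6 ester make C10 a doubly activated acceptor for C9. A chloride on C4 then lets the same ketone leave the ring by Favorskii contraction, which forms C4–C5, creates ring A and delivers C19 as the acid.
Further disconnections: the C7 aldehyde and C6 acid come from a temporary ε-lactone C6(=O)–O–C7 that ties the fragments and relays C8 to C9 and C10. C13–C16 comes from vinyl radical closure on a C12=C13 enone. The ester bond joins fragment 1 (ring C as a Birch dienol ether alcohol, C8 set by auxiliary-controlled reductive alkylation) and fragment 2 (chloro cycloheptenone acid from 2,6-dimethylcyclohexanone and a diazoacetate).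
Order of ring formation: ring C (from an arene), the seven-membered carbocycle, then the lactone ring and ring A together in the key step, then ring D. The lactone ring is opened at the end.

Key step: step 10

Remark: compounds 11 and 13 to 20 carry stereocentres in the six- or seven-membered carbocycle (C4, C5, C10) that are erased or reset later. They are used as mixtures and drawn without configuration there.
Assumption: the (R)-amine 2 is taken to direct the alkylation of step 3 to the face that gives the drawn C8 configuration, as expected for ortho-silyl benzamides of this amine. Should the other face react, the (S)-amine is used and nothing else changes.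

Step 1
Reactants: 1 2-bromo-5-methoxybenzoic acid; 2 (R)-2-(methoxymethyl)pyrrolidine
Product: 3 (R)-(2-bromo-5-methoxyphenyl)[2-(methoxymethyl)pyrrolidin-1-yl]methanone
Conditions: DCC, HOBt (cat.), CH2Cl2, 0 °C to rt
Reagents that add atoms: none
Why: Carbodiimide amide coupling should attach the proline-derived amine whose stereocentre later controls C8, and no new stereocentre is formed.

Step 2
Reactants: 3 (R)-(2-bromo-5-methoxyphenyl)[2-(methoxymethyl)pyrrolidin-1-yl]methanone
Product: 5 (R)-[5-methoxy-2-(trimethylsilyl)phenyl][2-(methoxymethyl)pyrrolidin-1-yl]methanone, via aryllithium 4 (not isolated)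
Conditions: n-BuLi, THF, −78 °C; then Me3SiCl, −78 °C to rt
Reagents that add atoms: chlorotrimethylsilane, C[Si](C)(C)Cl
Why: Bromine–lithium exchange at low temperature should outrun attack on the tertiary amide, and silylation of aryllithium 4 installs the removable ortho blocking group that later allows only one amide enolate geometry.

Step 3
Reactants: 5 (R)-[5-methoxy-2-(trimethylsilyl)phenyl][2-(methoxymethyl)pyrrolidin-1-yl]methanone; 6 2,3-dibromopropene
Product: 8 [(1S)-1-(2-bromoprop-2-en-1-yl)-5-methoxy-2-(trimethylsilyl)cyclohexa-2,5-dien-1-yl][(2R)-2-(methoxymethyl)pyrrolidin-1-yl]methanone, via potassium amide enolate 7 (not isolated)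
Conditions: K, NH3/THF, t-BuOH (1 equiv), −78 °C; piperylene; then 6, −78 °C
Reagents that add atoms: none
Why: In this auxiliary-controlled Birch reduction–alkylation the benzamide is reduced at the ipso and para carbons to the chelated enolate 7, whose geometry is fixed by the ortho silyl group, and the allylic bromide of 6 should enter at C8 from the face not covered by the methoxymethyl-bound potassium, which sets C8, while the vinylic bromide survives because excess metal is destroyed first.

Step 4
Reactants: 8 [(1S)-1-(2-bromoprop-2-en-1-yl)-5-methoxy-2-(trimethylsilyl)cyclohexa-2,5-dien-1-yl][(2R)-2-(methoxymethyl)pyrrolidin-1-yl]methanone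
Product: 9 [(1S)-1-(2-bromoprop-2-en-1-yl)-5-methoxy-2-(trimethylsilyl)cyclohexa-2,5-dien-1-yl]methanol
Conditions: LiH2NBH3, THF, 0 to 23 °C; aq NaOH work-up
Reagents that add atoms: none
Why: LiH2NBH3 is a small, strongly nucleophilic hydride donor that reduces hindered tertiary amides to primary alcohols with C–N cleavage, the basic work-up keeps the enol ether, and the quaternary C8 cannot epimerise.

Step 5
Reactants: 10 2,6-dimethylcyclohexanone
Product: 11 2-chloro-2,6-dimethylcyclohexanone
Conditions: SO2Cl2 (1 equiv), CH2Cl2, 0 °C to rt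
Reagents that add atoms: sulfuryl chloride, O=S(=O)(Cl)Cl
Why: Electrophilic α-chlorination through the more substituted enol should give the tertiary chloride, whose configuration is of no consequence.

Step 6
Reactants: 11 2-chloro-2,6-dimethylcyclohexanone; 12 tert-butyl diazoacetate
Product: 13 tert-butyl 3-chloro-3,7-dimethyl-2-oxocycloheptane-1-carboxylate
Conditions: BF3·OEt2, Et2O, −30 to 0 °C
Reagents that add atoms: none
Why: Lewis acid promoted diazoacetate homologation (Tiffeneau–Demjanov type ring expansion of a ketone) should insert the ester-bearing carbon C5 only on the methine side, because a chlorine-bearing carbon is a poor migrating group, and all stereocentres formed are erased or reset later.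

Step 7
Reactants: 13 tert-butyl 3-chloro-3,7-dimethyl-2-oxocycloheptane-1-carboxylate
Product: 16 tert-butyl 6-chloro-2,6-dimethyl-7-oxocyclohept-1-ene-1-carboxylate, via selenide 14 (not isolated), via selenoxide 15 (not isolated)
Conditions: PhSeCl, pyridine, CH2Cl2, 0 °C; then 30% H2O2, 0 °C to rt
Reagents that add atoms: none
Why: Selenenylation of the β-keto ester enol at C5 followed by selenoxide syn elimination should give the tetrasubstituted C5=C10 alkene, C10–H being the only β-hydrogen.

Step 8
Reactants: 16 tert-butyl 6-chloro-2,6-dimethyl-7-oxocyclohept-1-ene-1-carboxylate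
Product: 17 6-chloro-2,6-dimethyl-7-oxocyclohept-1-ene-1-carboxylic acid
Conditions: CF3CO2H/CH2Cl2 (1:4), 0 °C to rt
Reagents that add atoms: none
Why: Acidolysis of the tert-butyl ester by loss of isobutene frees the acid without base, which the chloro enone would not tolerate.

Step 9
Reactants: 17 6-chloro-2,6-dimethyl-7-oxocyclohept-1-ene-1-carboxylic acid; 9 [(1S)-1-(2-bromoprop-2-en-1-yl)-5-methoxy-2-(trimethylsilyl)cyclohexa-2,5-dien-1-yl]methanol
Product: 19 [(1S)-1-(2-bromoprop-2-en-1-yl)-5-methoxy-2-(trimethylsilyl)cyclohexa-2,5-dien-1-yl]methyl 6-chloro-2,6-dimethyl-7-oxocyclohept-1-ene-1-carboxylate, via acid chloride 18 (not isolated)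
Conditions: 1-chloro-N,N,2-trimethylprop-1-en-1-amine, CH2Cl2, 0 °C; then 9, pyridine, DMAP (cat.), 0 °C to rt
Reagents that add atoms: none
Why: Neutral conversion of the acid into acid chloride 18 and pyridine-buffered, DMAP-catalysed acylation of the neopentyl alcohol should form the C6(=O)–O–C7 tether without harming the acid-labile enol ether.

Step 10
Reactants: 19 [(1S)-1-(2-bromoprop-2-en-1-yl)-5-methoxy-2-(trimethylsilyl)cyclohexa-2,5-dien-1-yl]methyl 6-chloro-2,6-dimethyl-7-oxocyclohept-1-ene-1-carboxylate
Product: 23 16-bromo-11-oxo-6,7:13,16-diseco-ent-kaura-12,16-dien-6,7-olid-19-oic acid, via Michael adduct 20 (not isolated), via cyclopropanone 21 (not isolated), via potassium carboxylate 22 (not isolated)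
Conditions: Sc(OTf)3 (10 mol %), 2,6-di-tert-butylpyridine (20 mol %), 4 Å MS, CH2Cl2, −40 to 0 °C; then THF, 2 M aq KOH, 0 to 40 °C; then 2 M HCl to pH 1, rt (one flask)
Reagents that add atoms: potassium hydroxide, [K+].[OH-]; water, O
Why: In the first phase Sc(OTf)3 chelates the C19 and C6 carbonyl groups and the enol ether carbon C9 adds to the doubly activated C10 (Lewis acid catalysed Michael or ene-type addition of an alkyl enol ether to an alkylidene β-keto ester; 7-endo-trig closure of the ε-lactone ring), after which the C11 oxocarbenium ion gives its doubly allylic C12 proton to the enolate and leaves dienol ether 20. In the second phase KOH forms the β-keto lactone enolate, the tertiary C4 chloride ionises to a 2-oxyallyl species that closes in a disrotatory way to cyclopropanone 21 (new C4–C5 bond), hydroxide adds to C19 and the C19–C5 bond breaks toward the ester-stabilised C5 carbanion, so the seven-membered ring contracts to ring A and C19 leaves the ring as the acid on C4; this is the Favorskii rearrangement in the form known for 6-halo-2-(alkoxycarbonyl)cyclohexanones, which give cyclopentane-1,2-dicarboxylic acids. C9 is set by the tether, since the chain C8–C7–O–C6 can bring C10 only to the face of the flat diene that carries C7, and C10 is set by the fixed ring geometry of the acceptor (C6 is cis to the C20 methyl group) together with a chair-like extended transition state in which C5 is anti to C11, the only other low-strain arrangement placing the chelated dicarbonyl unit under ring C. C4 is set when C19 is pushed out of the ring toward the face of the small C20 methyl group and away from the ring C substituent on C10, both C4 epimers of 19 converging because the oxyallyl species is planar, and C5 is set by protonation from the face opposite the now axial C19 and C20 groups, which also gives the more stable equatorial C6. The step needs closure to the cyclopropanone to win over loss of HCl and over attack of hydroxide on the lactone or on C19 before ionisation, which the substrate secures by being fully enolised (the enolate shields both carbonyl groups), by the tertiary nature of the chloride and by ring C staying masked as a base-inert dienol ether without an acidic C9–H. In the last phase aqueous HCl protonates C14 ipso to silicon, the silyl group is lost, the dienol ether is hydrolysed to the conjugated C12=C13 enone and the carboxylic acid is set free.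

Step 11
Reactants: 23 16-bromo-11-oxo-6,7:13,16-diseco-ent-kaura-12,16-dien-6,7-olid-19-oic acid
Product: 24 11-oxo-6,7-seco-ent-kaur-16-en-6,7-olid-19-oic acid
Conditions: Bu3SnH (slow addition), AIBN (cat.), benzene, 80 °C
Reagents that add atoms: none
Why: Tin hydride mediated 5-exo-trig cyclisation of the C16 vinyl radical onto the enone β-carbon C13 should close ring D as the bicyclo[3.2.1]octane, and C13 can only form with the bridge on the face of ring C that carries C15.

Step 12
Reactants: 24 11-oxo-6,7-seco-ent-kaur-16-en-6,7-olid-19-oic acid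
Product: 25 7-hydroxy-11-oxo-6,7-seco-ent-kaur-16-ene-6,19-dioic acid
Conditions: LiOH, THF/H2O, 40 °C; then 1 M HCl to pH 3, 0 °C, used at once
Reagents that add atoms: lithium hydroxide, [Li+].[OH-]
Why: Saponification should open the ε-lactone, whose ester is locked in the reactive E conformation and can be assisted by the neighbouring C19 carboxylate, while C9–H lies near the plane of the C11 carbonyl group between two quaternary carbons and should therefore not exchange.

Step 13
Reactants: 25 7-hydroxy-11-oxo-6,7-seco-ent-kaur-16-ene-6,19-dioic acid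
Product: 26 7,11-dioxo-6,7-seco-ent-kaur-16-ene-6,19-dioic acid (CNP0408869.1)
Conditions: Dess–Martin periodinane, CH2Cl2, 0 °C to rt
Reagents that add atoms: none
Why: Dess–Martin oxidation should take the neopentyl primary alcohol to the aldehyde without over-oxidation and tolerates the free acids, the ketone and the exocyclic alkene, and C8 has no hydrogen that could epimerise.

Compound list
1 | 2-bromo-5-methoxybenzoic acid | COc1ccc(Br)c(C(=O)O)c1 | starting material
2 | (R)-2-(methoxymethyl)pyrrolidine | COC[C@H]1CCCN1 | starting material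
3 | (R)-(2-bromo-5-methoxyphenyl)[2-(methoxymethyl)pyrrolidin-1-yl]methanone | COc1ccc(Br)c(C(=O)N2CCC[C@@H]2COC)c1 | intermediate
4 | aryllithium from 3 | COc1ccc([Li])c(C(=O)N2CCC[C@@H]2COC)c1 | intermediate
5 | (R)-[5-methoxy-2-(trimethylsilyl)phenyl][2-(methoxymethyl)pyrrolidin-1-yl]methanone | COc1ccc([Si](C)(C)C)c(C(=O)N2CCC[C@@H]2COC)c1 | intermediate
6 | 2,3-dibromopropene | C=C(Br)CBr | starting material
7 | potassium amide enolate of the 1,4-dihydroarene | COC1=CC(=C([O-])N2CCC[C@@H]2COC)C([Si](C)(C)C)=CC1.[K+] | intermediate
8 | [(1S)-1-(2-bromoprop-2-en-1-yl)-5-methoxy-2-(trimethylsilyl)cyclohexa-2,5-dien-1-yl][(2R)-2-(methoxymethyl)pyrrolidin-1-yl]methanone | C=C(Br)C[C@]1(C(=O)N2CCC[C@@H]2COC)C([Si](C)(C)C)=CCC(OC)=C1 | intermediate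
9 | [(1S)-1-(2-bromoprop-2-en-1-yl)-5-methoxy-2-(trimethylsilyl)cyclohexa-2,5-dien-1-yl]methanol (fragment 1) | C=C(Br)C[C@]1(CO)C([Si](C)(C)C)=CCC(OC)=C1 | intermediate
10 | 2,6-dimethylcyclohexanone | CC1CCCC(C)C1=O | starting material
11 | 2-chloro-2,6-dimethylcyclohexanone | CC1CCCC(C)(Cl)C1=O | intermediate
12 | tert-butyl diazoacetate | CC(C)(C)OC(=O)C=[N+]=[N-] | starting material
13 | tert-butyl 3-chloro-3,7-dimethyl-2-oxocycloheptane-1-carboxylate | CC1CCCC(C)(Cl)C(=O)C1C(=O)OC(C)(C)C | intermediate
14 | tert-butyl 3-chloro-3,7-dimethyl-2-oxo-1-(phenylselanyl)cycloheptane-1-carboxylate | CC1CCCC(C)(Cl)C(=O)C1([Se]c2ccccc2)C(=O)OC(C)(C)C | intermediate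
15 | selenoxide of 14 | CC1CCCC(C)(Cl)C(=O)C1([Se](=O)c2ccccc2)C(=O)OC(C)(C)C | intermediate
16 | tert-butyl 6-chloro-2,6-dimethyl-7-oxocyclohept-1-ene-1-carboxylate | CC1=C(C(=O)OC(C)(C)C)C(=O)C(C)(Cl)CCC1 | intermediate
17 | 6-chloro-2,6-dimethyl-7-oxocyclohept-1-ene-1-carboxylic acid (fragment 2) | CC1=C(C(=O)O)C(=O)C(C)(Cl)CCC1 | intermediate
18 | 6-chloro-2,6-dimethyl-7-oxocyclohept-1-ene-1-carbonyl chloride | CC1=C(C(=O)Cl)C(=O)C(C)(Cl)CCC1 | intermediate
19 | ester of 9 with 17, both C4 epimers (tethered precursor) | C=C(Br)C[C@]1(COC(=O)C2=C(C)CCCC(C)(Cl)C2=O)C([Si](C)(C)C)=CCC(OC)=C1 | intermediate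
20 | Michael adduct: β-keto ε-lactone with the C9–C10 bond syn to C7, ring C as 11-methoxy-11,13-diene bearing 14-SiMe3, seven-membered chloro ketone ring | C=C(Br)C[C@]2(CO3)C([Si](C)(C)C)=CC=C(OC)[C@H]2[C@]1(C)CCCC(C)(Cl)C(=O)C1C3=O | intermediate
21 | cyclopropanone: C4–C5 bond formed, C19 carbonyl bridging C4 and C5 on the face of C20 | C=C(Br)C[C@]2(CO3)C([Si](C)(C)C)=CC=C(OC)[C@H]2[C@]1(C)CCC[C@@]4(C)C(=O)[C@@]14C3=O | intermediate
22 | potassium 16-bromo-11-methoxy-14-(trimethylsilyl)-6,7:13,16-diseco-ent-kaura-11,13,16-trien-6,7-olid-19-oate | C=C(Br)C[C@]2(CO3)C([Si](C)(C)C)=CC=C(OC)[C@H]2[C@]1(C)CCC[C@@](C)(C(=O)[O-])[C@H]1C3=O.[K+] | intermediate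
23 | 16-bromo-11-oxo-6,7:13,16-diseco-ent-kaura-12,16-dien-6,7-olid-19-oic acid (C20, C19 and C6 on one face of ring A, C9 on the other) | C=C(Br)C[C@]2(CO3)CC=CC(=O)[C@H]2[C@]1(C)CCC[C@@](C)(C(=O)O)[C@H]1C3=O | intermediate
24 | 11-oxo-6,7-seco-ent-kaur-16-en-6,7-olid-19-oic acid | C=C1C[C@]2(CO3)C[C@H]1CC(=O)[C@H]2[C@]1(C)CCC[C@@](C)(C(=O)O)[C@H]1C3=O | intermediate
25 | 7-hydroxy-11-oxo-6,7-seco-ent-kaur-16-ene-6,19-dioic acid | C=C1C[C@]2(CO)C[C@H]1CC(=O)[C@H]2[C@]1(C)CCC[C@@](C)(C(=O)O)[C@H]1C(=O)O | intermediate
26 | 7,11-dioxo-6,7-seco-ent-kaur-16-ene-6,19-dioic acid (CNP0408869.1) | C=C1C[C@]2(C=O)C[C@H]1CC(=O)[C@H]2[C@]1(C)CCC[C@@](C)(C(=O)O)[C@H]1C(=O)O | target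

Total step count: 13. Longest linear sequence: 9 steps (steps 1 to 4, then 9 to 13; the branch of steps 5 to 8, then 9 to 13, is equally long).

Steps most likely to fail

Step 10.
- **Risk:** The 7-endo closure onto the tetrasubstituted acceptor may be slow, so that hydrolysis of the enol ether or deconjugation of the acceptor takes over. In the basic phase, loss of HCl or solvolysis of the tertiary chloride may compete with closure to the cyclopropanone.
- **Fallback:** It gives up the tether and makes the union intermolecular. It sets out from 9 and 16 and comes back to the route at 25.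
- Alcohol 9 is silylated (TBSCl, imidazole, DMF) to the tert-butyldimethylsilyl ether F1.
- F1 and the tert-butyl ester 16 are joined by a Lewis acid promoted Michael addition (Sc(OTf)3 or SnCl4, CH2Cl2, low temperature) through an open antiperiplanar transition state to the untethered adduct F2. Diastereomers at C9 and C10 are separated here if facial selectivity is poor.
- Aqueous KOH in THF effects the Favorskii contraction to the ring A monoacid tert-butyl ester F3.
- CF3CO2H, then aqueous HCl, removes the tert-butyl ester, both silyl groups and the enol ether to give the bromoallyl enone hydroxy diacid F4.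
- Bu3SnH/AIBN closes ring D and gives 25.

Step 6.
- **Risk:** Addition of the diazoacetate to the hindered, doubly α-branched chloro ketone may be slower than Lewis acid induced decomposition of the diazo compound or closure to the glycidic ester.
- **Fallback:** It reverses the order of halogenation and homologation. It sets out from 10 and 12 and comes back at 13.
- The symmetrical and less hindered ketone 10 is homologated with 12 and BF3·OEt2 to tert-butyl 3,7-dimethyl-2-oxocycloheptane-1-carboxylate F5.
- The β-keto ester dianion of F5 (2 equiv LDA, THF, −78 to 0 °C) reacts at its more basic α' carbon C4 with hexachloroethane to give 13.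

Step 4.
- **Risk:** Hydride delivery to the very hindered amide carbonyl may stall, or the hemiaminal may collapse with C–O cleavage toward the amine.
- **Fallback:** It activates the amide instead of forcing the reduction. It sets out from 8 and comes back at 9.
- Methyl triflate (CH2Cl2, rt) alkylates the amide oxygen to the O-methyl imidate triflate F6.
- Hydrolysis in pH 7 phosphate buffer expels the amine and gives the methyl ester F7.
- LiAlH4 (Et2O, 0 °C) reduces F7 to 9.

Further compounds
F1 | step 10 | tert-butyl{[(1S)-1-(2-bromoprop-2-en-1-yl)-5-methoxy-2-(trimethylsilyl)cyclohexa-2,5-dien-1-yl]methoxy}dimethylsilane | C=C(Br)C[C@]1(CO[Si](C)(C)C(C)(C)C)C([Si](C)(C)C)=CCC(OC)=C1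
F2 | step 10 | untethered Michael adduct (tert-butyl β-keto ester, C7 silyl ether, ring C dienol ether) | C=C(Br)C[C@]2(CO[Si](C)(C)C(C)(C)C)C([Si](C)(C)C)=CC=C(OC)[C@H]2[C@]1(C)CCCC(C)(Cl)C(=O)C1C(=O)OC(C)(C)C
F3 | step 10 | ring-contracted C19 acid with C6 tert-butyl ester | C=C(Br)C[C@]2(CO[Si](C)(C)C(C)(C)C)C([Si](C)(C)C)=CC=C(OC)[C@H]2[C@]1(C)CCC[C@@](C)(C(=O)O)[C@H]1C(=O)OC(C)(C)C
F4 | step 10 | 16-bromo-7-hydroxy-11-oxo-6,7:13,16-diseco-ent-kaura-12,16-diene-6,19-dioic acid | C=C(Br)C[C@]2(CO)CC=CC(=O)[C@H]2[C@]1(C)CCC[C@@](C)(C(=O)O)[C@H]1C(=O)O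
F5 | step 6 | tert-butyl 3,7-dimethyl-2-oxocycloheptane-1-carboxylate | CC1CCCC(C)C(=O)C1C(=O)OC(C)(C)C
F6 | step 4 | O-methyl imidate triflate of 8 | C=C(Br)C[C@]1(C(OC)=[N+]2CCC[C@@H]2COC)C([Si](C)(C)C)=CCC(OC)=C1.[O-]S(=O)(=O)C(F)(F)F
F7 | step 4 | methyl (1S)-1-(2-bromoprop-2-en-1-yl)-5-methoxy-2-(trimethylsilyl)cyclohexa-2,5-diene-1-carboxylate | C=C(Br)C[C@]1(C(=O)OC)C([Si](C)(C)C)=CCC(OC)=C1
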